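## The problem

Target 18 is an achiral bibenzyl. Ring A carries a methoxy group, a hydroxyl, two 4-hydroxybenzyl groups and the ethylene bridge, with one ring hydrogen left. Ring B carries a hydroxyl ortho to the bridge and a third 4-hydroxybenzyl group para to that hydroxyl. There are no stereocentres, so the task is regiochemical: five substituents must be placed on ring A, and the bridge must enter ring B ortho to oxygen. The bridge carbon on ring A lies between two benzyl groups, so any reaction that makes this carbon tetrahedral or brings it to a catalyst surface is slowed by two ortho substituents. All free positions of a 3,5-dioxygenated ring A precursor are activated, so direct electrophilic benzylation cannot be trusted and the diarylmethane bonds are better made by cross-coupling at halogenated positions. Five phenols must be carried past one methyl ether that stays, which points to benzyl ethers; these and the electron-rich diarylmethane links do not tolerate hot strong acid. The key step is made possible by the ring B hydroxyl on the carbon next to the bridge-bearing carbon. An O–N tether from that oxygen to the ring A end of the bridge can deliver the second bridge carbon to the ortho position through a six-atom array, and because ring B is para-substituted its two ortho positions are equivalent.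

## Retrosynthesis

**18 from 17.** The ring B hydroxyl oxygen is reconnected to the bridge carbon next to ring A and the bridge is unsaturated, giving 2-arylbenzofuran 17 with the four remaining phenols as benzyl ethers. The furan is a temporary ring: its reductive opening gives both bridge methylenes and the ring B hydroxyl, and the same reduction removes the benzyl groups. Furan C2 lies beside a doubly ortho-substituted aryl group, so the forward step should use electron transfer, not a catalyst surface.

**17 from 14 (key disconnection).** The bond between furan C3 and C3a (bridge carbon to the ortho carbon of ring B) and the C2–O bond are cut, and nitrogen is placed between oxygen and C2. This gives O-aryl ketoxime ether 14. Against ortho-halogenation and cross-coupling, or Friedel–Crafts alkylation of a ring B phenol, this cut needs no functional group on ring B other than its own oxygen and cannot give a meta or para isomer. The forward reaction must form the enamine tautomer of 14 under acid mild enough for benzyl ethers.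

**14 from 9 and 13.** The O–aryl bond is cut, giving ketoxime 9 and arylboronic acid 13. Condensing a preformed O-aryl nitrogen component with a carbonyl compound would require attack at the blocked carbon. Arylation at the oxime oxygen, three atoms away from it, does not.

**9 from 7.** The C–N bond of the oxime is cut back to terminal alkyne 7, not to a carbonyl group. A carbonyl condensation would pass through a tetrahedral carbon between two ortho benzyl groups, which is the known weakness of di-ortho-substituted acetophenones. Addition of the N–O unit across the triple bond takes this carbon only from sp to sp2, and the oxidation level is the same.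

**7 from 6.** One carbon is removed, giving aldehyde 6. A formyl group stays reactive between two ortho substituents because its own substituent is hydrogen.

**6 from 3 and 5.** Both aryl–CH2 bonds on ring A are cut, giving dibromoaldehyde 3 and two equivalents of benzylic zinc reagent 5. The positions are fixed by the halogens, not by the electronic bias of the ring.

**3 from 2 from 1.** The two C–Br bonds and the O-benzyl bond are cut back to commercial phenol aldehyde 1; the formyl group and the two alkoxy groups of 2 together direct bromination to the two positions needed.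

**13 from 11 from 5 and 10; 5 from 4.** The C–B bond and then the aryl–CH2 bond are cut. The same zinc reagent 5, made from commercial chloride 4, serves both fragments, and dihalide 10 supplies ring B.

## Roads not taken

**Alternative 1:** The three 4-hydroxyphenyl rings are cut out altogether. Tris(ethynyl ketone) A2, built on the protected bibenzyl core, would react with three equivalents of Danishefsky's diene A3 in Diels–Alder reactions that aromatise on acidic work-up to the tris(4-hydroxybenzoyl) compound A1.
- Merits: six C–C bonds and three rings form in one operation, the regiochemistry of each cycloaddition is set electronically (hydroxyl para to the acyl carbon), and no transition metal is needed. In bonds formed per step it is clearly ahead of the chosen plan.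
- Weak points: the rings it builds are the ones that can be bought in chloride 4. The hard parts, the fully substituted ring A and the ring B junction, must already be present in A2, whose three ynones (two flanking the bridge) need several steps each and are sensitive Michael acceptors. Three diaryl ketones must afterwards be reduced to methylene, two of them in hindered positions.
- Comparison: the chosen plan forms only one C–C bond in its key step, but that bond is the ring B junction, made with built-in regiocontrol.

**Alternative 2:** Ring A is cut at C4–C5 and C5–C6. The dianion of diketone A5 would be C-acylated by cinnamate ester A6 and the chain closed by aldol condensation to give stilbene resorcinol A4.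
- Merits: it is convergent, it sets all ring A substituents in one step without any reaction at a hindered aromatic position, and its end game (hydrogenation of an exposed stilbene together with debenzylation) is simpler than the furan opening used here. In these respects it is the better road.
- Weak points: the ring closure must use the least acidic methylene of the chain against O-cyclisation to a pyranone-type ring and conjugate addition to the enone. The two ring A hydroxyls of A4 are equivalent, so the single methylation needed is statistical.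
- Comparison: the chosen plan is longer in the ring A series, but every bond it makes has only one possible regiochemical outcome.

**Alternative 3:** The three CH2–aryl bonds to the hydroxyphenyl rings are cut. Tris(methyl carbonate) A8 would couple with three equivalents of boronic acid A9 under palladium catalysis to give A7, the pentabenzyl ether of 18.
- Merits: three identical bonds form in one late step, and A7 is one mild hydrogenolysis from the target, with no furan to open. The end game is better than the chosen one.
- Weak points: A8 already contains the bibenzyl junction and a ring A with two oxygenated benzylic carbons flanking the bridge, so the hard problems are moved into an unspecified core synthesis. Two of the three benzylic carbonates are doubly ortho-substituted and alkoxy-activated, so they ionise easily and form the benzylpalladium intermediate slowly; incomplete threefold coupling would give mixtures.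
- Comparison: the chosen plan makes the corresponding ring A bonds at aryl C–Br bonds, where oxidative addition is reliable, and it also provides the ring B junction.

Key step: step 10

## Route

Remark: 18 has no stereocentre. Oxime 9 and oxime ether 14 are drawn as E isomers, but either geometry enters step 10 through the same enamine tautomer.

Step 1
Reactants: 1 3-hydroxy-5-methoxybenzaldehyde
Product: 2 3-(benzyloxy)-5-methoxybenzaldehyde
Conditions: BnBr, K2CO3, DMF, rt
Reagents that add atoms: benzyl bromide, BrCc1ccccc1
Why: Williamson ether synthesis on the phenoxide; the benzyl ether should last until the final reduction, which removes it.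

Step 2
Reactants: 2 3-(benzyloxy)-5-methoxybenzaldehyde
Product: 3 3-(benzyloxy)-2,6-dibromo-5-methoxybenzaldehyde
Conditions: NBS (2.1 equiv), MeCN, 0 °C to rt, dark
Reagents that add atoms: N-bromosuccinimide, O=C1CCC(=O)N1Br
Why: Electrophilic aromatic bromination; each position ortho to the formyl group is para to one alkoxy group and ortho to the other and should react before the position between the two alkoxy groups, as is known for 3,5-dialkoxybenzaldehydes.

Step 3
Reactants: 4 4-(benzyloxy)benzyl chloride
Product: 5 [4-(benzyloxy)benzyl]zinc chloride (THF solution, titrated and used in steps 4 and 7)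
Conditions: Zn dust (activated with BrCH2CH2Br, TMSCl), LiCl, THF, 25 °C
Reagents that add atoms: zinc, [Zn]
Why: LiCl-assisted direct insertion of zinc into a benzylic C–Cl bond; electron-rich benzylic chlorides insert readily and the magnesium-free reagent shows little Wurtz coupling.

Step 4
Reactants: 3 3-(benzyloxy)-2,6-dibromo-5-methoxybenzaldehyde; 5 [4-(benzyloxy)benzyl]zinc chloride (2.6 equiv)
Product: 6 3-(benzyloxy)-2,6-bis[4-(benzyloxy)benzyl]-5-methoxybenzaldehyde
Conditions: Pd(OAc)2 (2 mol %), SPhos (4 mol %), THF, 25 to 50 °C
Reagents that add atoms: none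
Why: Twofold Negishi cross-coupling; the biaryl dialkylphosphine lets zerovalent palladium insert into C–Br bonds flanked by formyl and alkoxy groups, and a benzylic zinc chloride free of magnesium salts adds to aldehydes much more slowly than it transmetalates.

Step 5
Reactants: 6 3-(benzyloxy)-2,6-bis[4-(benzyloxy)benzyl]-5-methoxybenzaldehyde
Product: 7 1-(benzyloxy)-2,4-bis[4-(benzyloxy)benzyl]-3-ethynyl-5-methoxybenzene
Conditions: Ohira–Bestmann reagent, K2CO3, MeOH/THF, rt
Reagents that add atoms: dimethyl (1-diazo-2-oxopropyl)phosphonate, CC(=O)C(=[N+]=[N-])P(=O)(OC)OC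
Why: Seyferth–Gilbert homologation in the Ohira–Bestmann form (olefination to a diazoalkene, loss of N2, 1,2-shift of the alkylidene carbene); the formyl group should react although flanked because its own substituent is hydrogen.

Step 6
Reactants: 7 1-(benzyloxy)-2,4-bis[4-(benzyloxy)benzyl]-3-ethynyl-5-methoxybenzene
Product: 9 (E)-1-{3-(benzyloxy)-2,6-bis[4-(benzyloxy)benzyl]-5-methoxyphenyl}ethan-1-one oxime, via N-hydroxy enamine 8 (not isolated)
Conditions: NH2OH (50 % aq, 5 equiv), 1,4-dioxane, 110 °C, sealed tube
Reagents that add atoms: hydroxylamine, NO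
Why: Cope-type (reverse Cope) hydroamination of a terminal arylalkyne: nitrogen bonds to the internal carbon while the O–H hydrogen passes to the terminal carbon in a five-membered array, and N-vinylhydroxylamine 8 tautomerises to the methyl ketoxime. The carbon that becomes C=N goes only from sp to sp2, so the crowded tetrahedral intermediate of a carbonyl condensation is avoided.

Step 7
Reactants: 5 [4-(benzyloxy)benzyl]zinc chloride (1.1 equiv); 10 1-bromo-4-iodobenzene
Product: 11 1-(benzyloxy)-4-(4-bromobenzyl)benzene
Conditions: Pd(PPh3)4 (2 mol %), THF, 25 °C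
Reagents that add atoms: none
Why: Chemoselective Negishi coupling; at room temperature zerovalent palladium inserts into C–I much faster than into C–Br, so the bromide remains for step 8.

Step 8
Reactants: 11 1-(benzyloxy)-4-(4-bromobenzyl)benzene
Product: 13 {4-[4-(benzyloxy)benzyl]phenyl}boronic acid, via aryllithium 12 (not isolated)
Conditions: n-BuLi, THF, −78 °C; B(Oi-Pr)3, −78 °C to rt; 1 M HCl
Reagents that add atoms: triisopropyl borate, CC(C)OB(OC(C)C)OC(C)C; water, O; n-butyllithium, CCCC[Li] (its lithium appears only in 12)
Why: Bromine–lithium exchange, borylation and hydrolysis; at −78 °C the exchange is far faster than deprotonation of the diarylmethane or benzyl ether methylenes.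

Step 9
Reactants: 9 (E)-1-{3-(benzyloxy)-2,6-bis[4-(benzyloxy)benzyl]-5-methoxyphenyl}ethan-1-one oxime; 13 {4-[4-(benzyloxy)benzyl]phenyl}boronic acid (2 equiv)
Product: 14 (E)-1-{3-(benzyloxy)-2,6-bis[4-(benzyloxy)benzyl]-5-methoxyphenyl}ethan-1-one O-{4-[4-(benzyloxy)benzyl]phenyl}oxime
Conditions: Cu(OAc)2 (1.5 equiv), pyridine, 4 Å MS, ClCH2CH2Cl, air, rt
Reagents that add atoms: none
Why: Chan–Lam oxidative coupling of an oxime O–H with an arylboronic acid; the reacting oxygen is remote from the congested carbon, and N-arylation to a nitrone is disfavoured because nitrogen sits next to that carbon.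

Step 10
Reactants: 14 (E)-1-{3-(benzyloxy)-2,6-bis[4-(benzyloxy)benzyl]-5-methoxyphenyl}ethan-1-one O-{4-[4-(benzyloxy)benzyl]phenyl}oxime
Product: 17 2-{3-(benzyloxy)-2,6-bis[4-(benzyloxy)benzyl]-5-methoxyphenyl}-5-[4-(benzyloxy)benzyl]-1-benzofuran, via N-aryloxy enamine 15 (not isolated), via ortho-hydroxyaryl ketimine 16 (not isolated)
Conditions: MsOH (3 equiv), THF, 60 °C
Reagents that add atoms: none
Why: N-Protonation lets the oxime ether tautomerise to N-aryloxy enamine 15, which undergoes a chair-like [3,3] sigmatropic shift: the enamine CH2 carbon bonds to the ortho carbon of the aryloxy ring as the weak N–O bond breaks. Rearomatisation of the resulting dienone gives ortho-hydroxyaryl ketimine 16. Its phenol oxygen adds to the protonated imine carbon in a 5-exo-trig closure, and loss of ammonia from the 2-amino-2,3-dihydrobenzofuran gives the aromatic furan. The closest known reaction is the acid-promoted rearrangement of O-aryl ketoxime ethers to benzofurans, the oxygen analogue of the Fischer indole synthesis. No stereocentre is formed. The step needs regioselectivity on both sides: the oxime has a single enolisable methyl group, and the para-substituted aryloxy ring has two equivalent ortho positions. The crowded ring A aryl group is twisted out of the reacting array, and the bond is made at the unhindered CH2 terminus, so the two ortho benzyl groups should not slow the shift. A sulfonic acid at 60 °C is chosen so that benzyl ethers and diarylmethane links should survive.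

Step 11
Reactants: 17 2-{3-(benzyloxy)-2,6-bis[4-(benzyloxy)benzyl]-5-methoxyphenyl}-5-[4-(benzyloxy)benzyl]-1-benzofuran
Product: 18 2,4-bis(4-hydroxybenzyl)-3-{2-[2-hydroxy-5-(4-hydroxybenzyl)phenyl]ethyl}-5-methoxyphenol (CNP0134121.0)
Conditions: Na (excess), NH3(l)/THF, −78 to −33 °C; then solid NH4Cl
Reagents that add atoms: none
Why: Dissolving-metal reduction: electron transfer cleaves the four benzyl aryl ethers to phenoxides and toluene and reduces the 2-arylbenzofuran (an aryl styryl ether) through the 2,3-dihydro stage to the phenoxide formed by benzylic C2–O cleavage, as known for benzofurans and 2-aryl-2,3-dihydrobenzofurans with alkali metals. Electron transfer needs no catalyst surface at the shielded C2, and the rings, all phenoxides by then, should resist Birch reduction without an added alcohol.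

## Compound list

1 | 3-hydroxy-5-methoxybenzaldehyde | COc1cc(O)cc(C=O)c1 | starting material
2 | 3-(benzyloxy)-5-methoxybenzaldehyde | COc1cc(OCc2ccccc2)cc(C=O)c1 | intermediate
3 | 3-(benzyloxy)-2,6-dibromo-5-methoxybenzaldehyde | COc1cc(OCc2ccccc2)c(Br)c(C=O)c1Br | intermediate
4 | 4-(benzyloxy)benzyl chloride | ClCc1ccc(OCc2ccccc2)cc1 | starting material
5 | [4-(benzyloxy)benzyl]zinc chloride | Cl[Zn]Cc1ccc(OCc2ccccc2)cc1 | intermediate
6 | 3-(benzyloxy)-2,6-bis[4-(benzyloxy)benzyl]-5-methoxybenzaldehyde | COc1cc(OCc2ccccc2)c(Cc2ccc(OCc3ccccc3)cc2)c(C=O)c1Cc1ccc(OCc2ccccc2)cc1 | intermediate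
7 | 1-(benzyloxy)-2,4-bis[4-(benzyloxy)benzyl]-3-ethynyl-5-methoxybenzene | COc1cc(OCc2ccccc2)c(Cc2ccc(OCc3ccccc3)cc2)c(C#C)c1Cc1ccc(OCc2ccccc2)cc1 | intermediate
8 | N-(1-{3-(benzyloxy)-2,6-bis[4-(benzyloxy)benzyl]-5-methoxyphenyl}vinyl)hydroxylamine | C=C(NO)c1c(Cc2ccc(OCc3ccccc3)cc2)c(OC)cc(OCc2ccccc2)c1Cc1ccc(OCc2ccccc2)cc1 | intermediate
9 | (E)-1-{3-(benzyloxy)-2,6-bis[4-(benzyloxy)benzyl]-5-methoxyphenyl}ethan-1-one oxime | C/C(=N\O)c1c(Cc2ccc(OCc3ccccc3)cc2)c(OC)cc(OCc2ccccc2)c1Cc1ccc(OCc2ccccc2)cc1 | intermediate
10 | 1-bromo-4-iodobenzene | Brc1ccc(I)cc1 | starting material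
11 | 1-(benzyloxy)-4-(4-bromobenzyl)benzene | Brc1ccc(Cc2ccc(OCc3ccccc3)cc2)cc1 | intermediate
12 | {4-[4-(benzyloxy)benzyl]phenyl}lithium | [Li]c1ccc(Cc2ccc(OCc3ccccc3)cc2)cc1 | intermediate
13 | {4-[4-(benzyloxy)benzyl]phenyl}boronic acid | OB(O)c1ccc(Cc2ccc(OCc3ccccc3)cc2)cc1 | intermediate
14 | (E)-1-{3-(benzyloxy)-2,6-bis[4-(benzyloxy)benzyl]-5-methoxyphenyl}ethan-1-one O-{4-[4-(benzyloxy)benzyl]phenyl}oxime | C/C(=N\Oc1ccc(Cc2ccc(OCc3ccccc3)cc2)cc1)c1c(Cc2ccc(OCc3ccccc3)cc2)c(OC)cc(OCc2ccccc2)c1Cc1ccc(OCc2ccccc2)cc1 | intermediate
15 | N-(1-{3-(benzyloxy)-2,6-bis[4-(benzyloxy)benzyl]-5-methoxyphenyl}vinyl)-O-{4-[4-(benzyloxy)benzyl]phenyl}hydroxylamine | C=C(NOc1ccc(Cc2ccc(OCc3ccccc3)cc2)cc1)c1c(Cc2ccc(OCc3ccccc3)cc2)c(OC)cc(OCc2ccccc2)c1Cc1ccc(OCc2ccccc2)cc1 | intermediate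
16 | 4-[4-(benzyloxy)benzyl]-2-(2-{3-(benzyloxy)-2,6-bis[4-(benzyloxy)benzyl]-5-methoxyphenyl}-2-iminoethyl)phenol | N=C(Cc1cc(Cc2ccc(OCc3ccccc3)cc2)ccc1O)c1c(Cc2ccc(OCc3ccccc3)cc2)c(OC)cc(OCc2ccccc2)c1Cc1ccc(OCc2ccccc2)cc1 | intermediate
17 | 2-{3-(benzyloxy)-2,6-bis[4-(benzyloxy)benzyl]-5-methoxyphenyl}-5-[4-(benzyloxy)benzyl]-1-benzofuran | COc1cc(OCc2ccccc2)c(Cc2ccc(OCc3ccccc3)cc2)c(-c2cc3cc(Cc4ccc(OCc5ccccc5)cc4)ccc3o2)c1Cc1ccc(OCc2ccccc2)cc1 | intermediate
18 | 2,4-bis(4-hydroxybenzyl)-3-{2-[2-hydroxy-5-(4-hydroxybenzyl)phenyl]ethyl}-5-methoxyphenol (CNP0134121.0) | COc1cc(O)c(Cc2ccc(O)cc2)c(CCc2cc(Cc3ccc(O)cc3)ccc2O)c1Cc1ccc(O)cc1 | target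

## Step count and uncertain steps

Total: 11 steps. Longest linear sequence: 8 steps (steps 1, 2, 4, 5, 6, 9, 10, 11, from 1 to 18).

**Step 10 (key step).**
- Risk: the N–O bond may ionise under acid before the enamine tautomer forms, leading to Beckmann-type migration of the electron-rich, twisted ring A aryl group (anti to the aryloxy group in the E isomer) or to solvolysis. On long heating, benzyl or 4-benzyloxybenzyl groups may also be transferred between the electron-rich rings.
- First adjustment: change the trigger from protonation to N-trifluoroacetylation at low temperature.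
- Fallback: the same furan is closed by coupling and heteroannulation. Boronic acid 13 would be oxidised (H2O2, NaOH) to 4-[4-(benzyloxy)benzyl]phenol F1 and iodinated ortho to the hydroxyl (I2, NaHCO3) to give 4-[4-(benzyloxy)benzyl]-2-iodophenol F2. Sonogashira coupling of F2 with alkyne 7 (PdCl2(PPh3)2, CuI, Et3N, DMF, 70 °C), followed in the same flask by 5-endo-dig attack of the phenol on the alkyne, returns to the route at 17.

**Step 6.**
- Risk: N–C bond formation at the internal alkyne carbon may be slowed by the two ortho benzyl groups so far that thermal decomposition of hydroxylamine outruns the hydroamination.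
- Fallback: from 7, Markovnikov hydration (Ph3PAuNTf2 cat., aqueous 1,4-dioxane, 80 °C) would give 1-{3-(benzyloxy)-2,6-bis[4-(benzyloxy)benzyl]-5-methoxyphenyl}ethan-1-one F3. Condensation under forcing conditions (NH2OH·HCl, pyridine, sealed tube, 120 °C, prolonged) returns to 9.

**Step 4.**
- Risk: 1,2-addition of the benzylic zinc reagent to the formyl group during the slower second coupling, or stalling after the first coupling.
- Fallback: from 3, acetal formation (HC(OMe)3, MeOH, TsOH) would give 1-(benzyloxy)-2,4-dibromo-3-(dimethoxymethyl)-5-methoxybenzene F4. The twofold Negishi coupling with 5 can then be forced (more reagent, 60 °C) to give 1-(benzyloxy)-2,4-bis[4-(benzyloxy)benzyl]-3-(dimethoxymethyl)-5-methoxybenzene F5, and aqueous HCl in THF returns to 6.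

**Step 9.**
- Risk: protodeboronation and homocoupling of 13 may consume the boronic acid faster than the oxime is arylated, or the oxime may be N-arylated to a nitrone.
- Fallback: an Ullmann-type coupling with an aryl iodide. From 11, bromine–lithium exchange (n-BuLi, −78 °C) and an iodine quench would give 1-(benzyloxy)-4-(4-iodobenzyl)benzene F6, which is coupled with oxime 9 (CuI cat., 1,10-phenanthroline, Cs2CO3, toluene, 100 °C) to return to 14.

**Step 11.**
- Risk: reduction of the furan may stop once the molecule carries four phenoxide charges, because electron transfer into a polyanion is slow; prolonged exposure may cause reductive O-demethylation.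
- Fallback: from 17, hydrogenolysis (H2, 1 atm, Pd/C, EtOAc/MeOH) would remove the benzyl groups to give 2,4-bis(4-hydroxybenzyl)-3-[5-(4-hydroxybenzyl)-1-benzofuran-2-yl]-5-methoxyphenol F7. Ionic hydrogenation (Et3SiH, CF3CO2H) would saturate the furan to racemic 2,4-bis(4-hydroxybenzyl)-3-[5-(4-hydroxybenzyl)-2,3-dihydro-1-benzofuran-2-yl]-5-methoxyphenol F8, and hydrogenolysis of its benzylic C2–O bond (H2, 5 bar, Pd(OH)2/C, AcOH) returns to 18.

## Further compounds

F1 | step 10 | 4-[4-(benzyloxy)benzyl]phenol | Oc1ccc(Cc2ccc(OCc3ccccc3)cc2)cc1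
F2 | step 10 | 4-[4-(benzyloxy)benzyl]-2-iodophenol | Oc1ccc(Cc2ccc(OCc3ccccc3)cc2)cc1I
F3 | step 6 | 1-{3-(benzyloxy)-2,6-bis[4-(benzyloxy)benzyl]-5-methoxyphenyl}ethan-1-one | CC(=O)c1c(Cc2ccc(OCc3ccccc3)cc2)c(OC)cc(OCc2ccccc2)c1Cc1ccc(OCc2ccccc2)cc1
F4 | step 4 | 1-(benzyloxy)-2,4-dibromo-3-(dimethoxymethyl)-5-methoxybenzene | COc1cc(OCc2ccccc2)c(Br)c(C(OC)OC)c1Br
F5 | step 4 | 1-(benzyloxy)-2,4-bis[4-(benzyloxy)benzyl]-3-(dimethoxymethyl)-5-methoxybenzene | COc1cc(OCc2ccccc2)c(Cc2ccc(OCc3ccccc3)cc2)c(C(OC)OC)c1Cc1ccc(OCc2ccccc2)cc1
F6 | step 9 | 1-(benzyloxy)-4-(4-iodobenzyl)benzene | Ic1ccc(Cc2ccc(OCc3ccccc3)cc2)cc1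
F7 | step 11 | 2,4-bis(4-hydroxybenzyl)-3-[5-(4-hydroxybenzyl)-1-benzofuran-2-yl]-5-methoxyphenol | COc1cc(O)c(Cc2ccc(O)cc2)c(-c2cc3cc(Cc4ccc(O)cc4)ccc3o2)c1Cc1ccc(O)cc1
F8 | step 11 | 2,4-bis(4-hydroxybenzyl)-3-[5-(4-hydroxybenzyl)-2,3-dihydro-1-benzofuran-2-yl]-5-methoxyphenol (racemic) | COc1cc(O)c(Cc2ccc(O)cc2)c(C2Cc3cc(Cc4ccc(O)cc4)ccc3O2)c1Cc1ccc(O)cc1
A1 | alternative 1 | [4-(benzyloxy)-3-{2-[3-(benzyloxy)-2,6-bis(4-hydroxybenzoyl)-5-methoxyphenyl]ethyl}phenyl](4-hydroxyphenyl)methanone | COc1cc(OCc2ccccc2)c(C(=O)c2ccc(O)cc2)c(CCc2cc(C(=O)c3ccc(O)cc3)ccc2OCc2ccccc2)c1C(=O)c1ccc(O)cc1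
A2 | alternative 1 | 1,1'-{4-(benzyloxy)-2-[2-(2-(benzyloxy)-5-propioloylphenyl)ethyl]-6-methoxy-1,3-phenylene}bis(prop-2-yn-1-one) | COc1cc(OCc2ccccc2)c(C(=O)C#C)c(CCc2cc(C(=O)C#C)ccc2OCc2ccccc2)c1C(=O)C#C
A3 | alternative 1 | trans-1-methoxy-3-(trimethylsilyloxy)buta-1,3-diene (Danishefsky's diene) | CO/C=C/C(=C)O[Si](C)(C)C
A4 | alternative 2 | 4,6-bis[4-(benzyloxy)benzyl]-5-{(E)-2-[2-(benzyloxy)-5-(4-(benzyloxy)benzyl)phenyl]vinyl}benzene-1,3-diol | Oc1cc(O)c(Cc2ccc(OCc3ccccc3)cc2)c(/C=C/c2cc(Cc3ccc(OCc4ccccc4)cc3)ccc2OCc2ccccc2)c1Cc1ccc(OCc2ccccc2)cc1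
A5 | alternative 2 | 1,7-bis[4-(benzyloxy)phenyl]heptane-3,5-dione | O=C(CCc1ccc(OCc2ccccc2)cc1)CC(=O)CCc1ccc(OCc2ccccc2)cc1
A6 | alternative 2 | methyl (E)-3-{2-(benzyloxy)-5-[4-(benzyloxy)benzyl]phenyl}acrylate | COC(=O)/C=C/c1cc(Cc2ccc(OCc3ccccc3)cc2)ccc1OCc1ccccc1
A7 | alternative 3 | 1-(benzyloxy)-2,4-bis[4-(benzyloxy)benzyl]-3-{2-[2-(benzyloxy)-5-(4-(benzyloxy)benzyl)phenyl]ethyl}-5-methoxybenzene | COc1cc(OCc2ccccc2)c(Cc2ccc(OCc3ccccc3)cc2)c(CCc2cc(Cc3ccc(OCc4ccccc4)cc3)ccc2OCc2ccccc2)c1Cc1ccc(OCc2ccccc2)cc1
A8 | alternative 3 | {4-(benzyloxy)-2-[2-(2-(benzyloxy)-5-{[(methoxycarbonyl)oxy]methyl}phenyl)ethyl]-6-methoxy-1,3-phenylene}bis(methylene) dimethyl bis(carbonate) | COc1cc(OCc2ccccc2)c(COC(=O)OC)c(CCc2cc(COC(=O)OC)ccc2OCc2ccccc2)c1COC(=O)OC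
A9 | alternative 3 | [4-(benzyloxy)phenyl]boronic acid | OB(O)c1ccc(OCc2ccccc2)cc1
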